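Wednesday's run and Monday's run differ in reagent, yet they line up once each reading's time is multiplied by its run's reagent charge. Wednesday's last reading, at 34.2 M·s, stands at 35%, and Monday's third, at 34.8 M·s, stands at 36%. This line-up is read from the readings, at the one substrate charge of these runs, and we use the product as a count of how far a run has come.

| flask | substrate | reagent | remark | time |
|---|---|---|---|---|
| Wednesday's | 0.20 M | 0.19 M | run made earlier |  |
| Friday's | 0.20 M | 0.13 M | run made earlier |  |
| Monday's | 0.20 M | 0.29 M | run made earlier |  |
| ash | 0.20 M | 0.190 M | everything together at the start | 3.0 min |
| maple | 0.20 M | 0.190 M (fed, over 2.5 min) | all else is in the flask from the start; the feed brings no volume worth counting | 3.0 min |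
| alder | 0.20 M (fed, over 2.5 min) | 0.190 M | all else is in the flask from the start; the feed brings no volume worth counting | 3.0 min |

| run | time / min | target / % |
|---|---|---|
| Wednesday's | 0.500 | 3 |
| Wednesday's | 1.00 | 12 |
| Wednesday's | 1.50 | 22 |
| Wednesday's | 2.00 | 28 |
| Wednesday's | 2.50 | 33 |
| Wednesday's | 3.00 | 35 |
| Friday's | 0.250 | 2 |
| Friday's | 0.500 | 1 |
| Friday's | 0.833 | 10 |
| Friday's | 1.33 | 11 |
| Friday's | 2.00 | 19 |
| Friday's | 4.00 | 30 |
| Monday's | 0.667 | 13 |
| Monday's | 1.33 | 25 |
| Monday's | 2.00 | 36 |
| Monday's | 2.50 | 39 |
| Monday's | 3.00 | 46 |
| Monday's | 4.00 | 47 |

(scatter of a reading: 1.5 percentage points)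



* the best flask by amount of target, in percent of the substrate charged; "all alike" if 1.5 percentage points covers them all (ash / maple / alder / all alike)
* amount of target at the end, in percent of the substrate charged, ash
* amount of target at the end, in percent of the substrate charged, maple
* amount of target at the end, in percent of the substrate charged, alder

Ash repeats Wednesday's run, so we expect it at 35%. A fed flask can be bracketed by two extremes we can solve in the head. If the whole feed went in at the start, it would be ash again. If the whole feed came as a lump at the end of the feed, the charge would have 0.500 min in the flask, and Wednesday's run reads 3% at that time.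

A steady feed lies between these, and a parcel spends on average 1.75 min in the flask, its mean residence time. So maple gets 19.9 M·s, and this is the exposure, the reagent charge times the mean time the charge has spent in the flask. The charges are close, so we give alder the same count. Wednesday's readings on either side of that time average 25.0%, which is our figure for both fed flasks.

The forecast says 35% for ash, 24% for maple and 26% for alder, with ash best: “Both fed flasks should therefore fall short”.

The flasks give 34.2% for ash, 22.5% for maple and 22.4% for alder, so ash is best, 12 percentage points above maple, more than the margin.

    target ⇌ isomer of the product (K = 0.980, k = 0.00570 s⁻¹)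
    substrate + reagent → intermediate A (k = 0.0550 M⁻¹ s⁻¹)
    intermediate A → target (k = 0.0140 s⁻¹)
    reagent + intermediate A ⇌ intermediate B (K = 3.00 M⁻¹, k = 0.00340 M⁻¹ s⁻¹)

The exposure 19.9 M·s read 25.0%, and maple stands 2.5 points below that. The neighbour of alder with 0.76 M of reagent keeps the same mean time, so its exposure is 79.8 M·s. Monday's last reading has 69.6 M·s and stands at 47%, so this neighbour lies further out than that reading, and the count has no reading to offer for it. The neighbour gives 41.8% of target, with 7.55% of the substrate left and 30.2% standing as intermediate A.

(The earlier runs and the new flask were generated by integration on assumed constants; scatter was added.)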